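**Plan**

- Enabling feature: ring C (O1, C2, C3, C4, C4a, C8a) is a 2-aryl-3-oxy-2,3-dihydropyran-4-one whose O1–C2 unit is the carbonyl group of 4-hydroxybenzaldehyde. Ring C and both stereocentres (C2, C3) can therefore be made before ring A, and the C4a=C8a enol ether bond is kept as the handle for ring A.
- Retrosynthetic cuts, in order: the O7–CH2 ether of the side chain; C4a–C5 and C8–C8a of ring A ([4+2] addition of a 1,1,3-trioxygenated diene, with a sulfinyl group at C4a as activator and leaving group); C2–C3 and O1–C8a of ring C (formal hetero-Diels–Alder reaction).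
- Forward order: diene and silyl-protected aldehyde, then ring C, sulfenylation and oxidation at C4a, ring A, debenzylation at O3, alkylation at O7, and desilylation at O4'.
- Stereochemistry: C2 comes from the (S)-BINOL/Ti(OiPr)4 catalyst, C3 from equilibration next to the C4 ketone to the trans isomer, and the (E)-alkene from the SN2' opening of 2-methyl-2-vinyloxirane.

Key step: step 6

Assumption: the (S)-BINOL titanium complex is expected to leave the Si face of the aldehyde open, as it does towards simpler allyl and siloxydiene nucleophiles; if the 4-benzyloxy diene responds with the opposite sense, (R)-BINOL would be used with no other change.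

**Route**

Step 1
Reactants: 1 benzyloxyacetyl chloride
Product: 2 2-(benzyloxy)-N-methoxy-N-methylacetamide
Conditions: MeNHOMe·HCl, pyridine, CH2Cl2, 0 °C to rt
Reagents that add atoms: N,O-dimethylhydroxylamine hydrochloride, CNOC.Cl
Why: Acylation of the amine by the acid chloride gives the N-methoxy-N-methylamide needed for a clean ketone synthesis, and pyridine takes up the HCl.

Step 2
Reactants: 2 2-(benzyloxy)-N-methoxy-N-methylacetamide
Product: 3 1-(benzyloxy)but-3-yn-2-one
Conditions: HC≡CMgBr, THF, −20 to 0 °C; then cold 1 M HCl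
Reagents that add atoms: ethynylmagnesium bromide, C#C[Mg]Br
Why: Weinreb ketone synthesis, in which the chelated tetrahedral adduct holds until the quench so the alkynyl Grignard reagent adds once, and the cold acid keeps the released amine from adding to the ynone.

Step 3
Reactants: 3 1-(benzyloxy)but-3-yn-2-one
Product: 4 (3E)-1-(benzyloxy)-4-methoxybut-3-en-2-one
Conditions: MeOH (2 equiv), DABCO (10 mol %), CH2Cl2, 0 °C
Reagents that add atoms: methanol, CO
Why: Amine-catalysed conjugate addition of methanol to the terminal ynone should stop at the mono-adduct and give the thermodynamically preferred (E)-β-methoxy enone.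

Step 4
Reactants: 4 (3E)-1-(benzyloxy)-4-methoxybut-3-en-2-one
Product: 5 (1E,3Z)-4-(benzyloxy)-1-methoxy-3-(trimethylsilyloxy)buta-1,3-diene
Conditions: TMSOTf, Et3N, Et2O, 0 °C
Reagents that add atoms: trimethylsilyl trifluoromethanesulfonate, C[Si](C)(C)OS(=O)(=O)C(F)(F)F
Why: Soft enolisation of the only enolisable position gives the silyl enol ether, and the (Z)-isomer with the two oxygens cis is the usual outcome for α-alkoxy ketones.

Step 5
Reactants: 6 4-hydroxybenzaldehyde
Product: 7 4-(triisopropylsilyloxy)benzaldehyde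
Conditions: TIPSCl, imidazole, DMF, rt
Reagents that add atoms: triisopropylsilyl chloride, CC(C)[Si](Cl)(C(C)C)C(C)C
Why: Standard silylation of a phenol; the bulky aryl silyl ether should survive acid, hydrogenolysis and carbonate base and fall only to fluoride at the end.

Step 6
Reactants: 5 (1E,3Z)-4-(benzyloxy)-1-methoxy-3-(trimethylsilyloxy)buta-1,3-diene; 7 4-(triisopropylsilyloxy)benzaldehyde
Product: 10 (2R,3R)-3-(benzyloxy)-2-[4-(triisopropylsilyloxy)phenyl]-2,3-dihydro-4H-pyran-4-one, via aldol adduct 8 (not isolated), via cis-dihydropyranone 9 (not isolated)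
Conditions: (S)-BINOL (20 mol %), Ti(OiPr)4 (10 mol %), 4 Å MS, Et2O, −20 °C; then TFA, CH2Cl2, 0 °C; then Et3N, CH2Cl2, rt
Reagents that add atoms: none
Why: The (S)-BINOL/Ti(OiPr)4 complex binds the aldehyde of 7, and the silyl enol ether terminus of 5 (the carbon bearing OBn) adds to the carbonyl carbon in a Mukaiyama aldol step that forms C2–C3 and gives 8; trifluoroacetic acid then makes the new hydroxyl add to the β-methoxy enone and expel methanol, which forms O1–C6 of the pyranone (O1–C8a of the later flavanonol). The closest known reaction type is the BINOL titanium-catalysed formal hetero-Diels–Alder reaction of 1-methoxy-3-silyloxybutadienes, 4-oxygenated ones included, with aromatic aldehydes. Ring C closes by 6-endo-trig oxa-Michael addition followed by β-elimination of methanol. C2 is set by the catalyst, which should leave the Si face of the aldehyde open, and C3 is set thermodynamically: it is enolisable next to the C4 ketone, so triethylamine should convert any cis isomer 9 into trans 10, whose aryl and benzyloxy groups are both pseudo-equatorial. The step needs face selectivity at the aldehyde and a single bonding orientation; the orientation is secured because the silyl enol ether carbon is the only strongly nucleophilic site of 5 and the methoxy-bearing carbon the only position that can accept the hydroxyl and lose a leaving group, while the silyl ether keeps the phenol away from titanium.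

Step 7
Reactants: 10 (2R,3R)-3-(benzyloxy)-2-[4-(triisopropylsilyloxy)phenyl]-2,3-dihydro-4H-pyran-4-one
Product: 11 (2R,3R)-3-(benzyloxy)-5-(phenylsulfanyl)-2-[4-(triisopropylsilyloxy)phenyl]-2,3-dihydro-4H-pyran-4-one
Conditions: PhSCl, CH2Cl2, −78 °C; then Et3N, −78 to 0 °C
Reagents that add atoms: benzenesulfenyl chloride, ClSc1ccccc1
Why: Electrophilic sulfenylation of the enol ether carbon C5 of the vinylogous ester (addition of the sulfenyl chloride across C5=C6, then amine-induced loss of HCl) follows the addition–elimination course by which such pyranones are halogenated at C5.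

Step 8
Reactants: 11 (2R,3R)-3-(benzyloxy)-5-(phenylsulfanyl)-2-[4-(triisopropylsilyloxy)phenyl]-2,3-dihydro-4H-pyran-4-one
Product: 12 (2R,3R)-3-(benzyloxy)-5-(phenylsulfinyl)-2-[4-(triisopropylsilyloxy)phenyl]-2,3-dihydro-4H-pyran-4-one (both sulfur epimers)
Conditions: mCPBA (1.0 equiv), CH2Cl2, −78 °C
Reagents that add atoms: 3-chloroperoxybenzoic acid, OOC(=O)c1cccc(Cl)c1
Why: Sulfide to sulfoxide oxidation with one equivalent of peracid at low temperature is chemoselective, the electron-poor enol ether bond is not epoxidised, and the configuration at sulfur is immaterial because the group is lost later.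

Step 9
Reactants: 13 methyl acetoacetate
Product: 14 methyl 3-(trimethylsilyloxy)but-2-enoate (E/Z mixture)
Conditions: TMSCl, Et3N, hexane, rt
Reagents that add atoms: chlorotrimethylsilane, C[Si](C)(C)Cl
Why: O-Silylation of the enol form of the β-keto ester under amine base gives the silyl enol ether.

Step 10
Reactants: 14 methyl 3-(trimethylsilyloxy)but-2-enoate
Product: 15 1-methoxy-1,3-bis(trimethylsilyloxy)buta-1,3-diene
Conditions: LiN(iPr)2, THF, −78 °C; then TMSCl
Reagents that add atoms: chlorotrimethylsilane, C[Si](C)(C)Cl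
Why: Kinetic γ-deprotonation of the vinylogous ester and O-silylation of the dienolate gives the bis(silyloxy)diene; the geometry at the ketene acetal is immaterial.

Step 11
Reactants: 12 (2R,3R)-3-(benzyloxy)-5-(phenylsulfinyl)-2-[4-(triisopropylsilyloxy)phenyl]-2,3-dihydro-4H-pyran-4-one; 15 1-methoxy-1,3-bis(trimethylsilyloxy)buta-1,3-diene
Product: 18 (2R,3R)-3-(benzyloxy)-5,7-dihydroxy-2-[4-(triisopropylsilyloxy)phenyl]-2,3-dihydro-4H-chromen-4-one, via sulfinyl cycloadduct 16 (not isolated), via dienol silyl ether 17 (not isolated)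
Conditions: 15 (3 equiv), toluene, 80 °C; then 1 M HCl, THF, rt
Reagents that add atoms: none
Why: Proposed new method: the ketone and the sulfinyl group together should lower the LUMO of the C4a=C8a bond enough for a thermal, regioselective [4+2] addition in which the nucleophilic CH2 terminus of 15 bonds to C8a and the ketene acetal carbon to C4a (16); the cis C8a–H/C4a–S(O)Ph relationship made by suprafacial addition is what the sulfoxide syn-elimination needs (17), and acid then hydrolyses the silyl ethers and the mixed ketal so that ring A tautomerises to the 5,7-dihydroxyarene with C2 and C3 untouched; the closest known reaction type is the Diels–Alder, sulfenic acid elimination and aromatisation sequence of 2-sulfinyl quinones and 2-sulfinyl cycloalkenones with oxygenated siloxydienes, which has not been shown on a 5-sulfinyl-2,3-dihydropyran-4-one.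

Step 12
Reactants: 18 (2R,3R)-3-(benzyloxy)-5,7-dihydroxy-2-[4-(triisopropylsilyloxy)phenyl]-2,3-dihydro-4H-chromen-4-one
Product: 19 (2R,3R)-3,5,7-trihydroxy-2-[4-(triisopropylsilyloxy)phenyl]-2,3-dihydro-4H-chromen-4-one
Conditions: H2 (1 atm), Pd(OH)2/C, EtOAc, rt
Reagents that add atoms: none
Why: Catalytic hydrogenolysis of the benzyl ether frees the C3 hydroxyl before any alkene is present, while the silyl ether, the chelated aryl ketone and the cyclic C2–O1 bond should hold under these mild conditions.

Step 13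
Reactants: 20 2-methyl-2-vinyloxirane (racemic)
Product: 21 (2E)-4-chloro-2-methylbut-2-en-1-ol
Conditions: TiCl4, CH2Cl2, −90 °C
Reagents that add atoms: titanium tetrachloride, Cl[Ti](Cl)(Cl)Cl
Why: Lewis acid-mediated SN2' opening of the vinyl epoxide by chloride should give the (E)-1,4-chlorohydrin, with the epoxide stereocentre destroyed in the process.

Step 14
Reactants: 19 (2R,3R)-3,5,7-trihydroxy-2-[4-(triisopropylsilyloxy)phenyl]-2,3-dihydro-4H-chromen-4-one; 21 (2E)-4-chloro-2-methylbut-2-en-1-ol
Product: 22 (2R,3R)-3,5-dihydroxy-7-{[(2E)-4-hydroxy-3-methylbut-2-en-1-yl]oxy}-2-[4-(triisopropylsilyloxy)phenyl]-2,3-dihydro-4H-chromen-4-one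
Conditions: K2CO3 (1.1 equiv), NaI (cat.), acetone, 40 °C, under argon
Reagents that add atoms: none
Why: Williamson etherification at the only acidic, unchelated phenol (the 5-hydroxyl is hydrogen-bonded to the C4 carbonyl, the 3-hydroxyl and the reagent hydroxyl are alcohols, O4' is silylated), and SN2 attack at the primary allylic halide keeps the (E)-alkene.

Step 15
Reactants: 22 (2R,3R)-3,5-dihydroxy-7-{[(2E)-4-hydroxy-3-methylbut-2-en-1-yl]oxy}-2-[4-(triisopropylsilyloxy)phenyl]-2,3-dihydro-4H-chromen-4-one
Product: 23 (2R,3R)-3,5-dihydroxy-7-{[(2E)-4-hydroxy-3-methylbut-2-en-1-yl]oxy}-2-(4-hydroxyphenyl)-2,3-dihydro-4H-chromen-4-one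
Conditions: TBAF, AcOH, THF, 0 °C
Reagents that add atoms: none
Why: Fluoride cleaves the aryl silyl ether, and the acetic acid buffer should keep the base-sensitive dihydroflavonol from epimerising or ring-opening.

**Compound list**

1 | benzyloxyacetyl chloride | O=C(Cl)COCc1ccccc1 | starting material
2 | 2-(benzyloxy)-N-methoxy-N-methylacetamide | CON(C)C(=O)COCc1ccccc1 | intermediate
3 | 1-(benzyloxy)but-3-yn-2-one | C#CC(=O)COCc1ccccc1 | intermediate
4 | (3E)-1-(benzyloxy)-4-methoxybut-3-en-2-one | CO/C=C/C(=O)COCc1ccccc1 | intermediate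
5 | (1E,3Z)-4-(benzyloxy)-1-methoxy-3-(trimethylsilyloxy)buta-1,3-diene | CO/C=C/C(O[Si](C)(C)C)=C/OCc1ccccc1 | intermediate
6 | 4-hydroxybenzaldehyde | O=Cc1ccc(O)cc1 | starting material
7 | 4-(triisopropylsilyloxy)benzaldehyde | O=Cc1ccc(O[Si](C(C)C)(C(C)C)C(C)C)cc1 | intermediate
8 | (1E,5R)-4-(benzyloxy)-5-hydroxy-1-methoxy-5-[4-(triisopropylsilyloxy)phenyl]pent-1-en-3-one (both C4 epimers, possibly in part as the O-trimethylsilyl ether) | CO/C=C/C(=O)C(OCc1ccccc1)[C@H](O)c1ccc(O[Si](C(C)C)(C(C)C)C(C)C)cc1 | intermediate (not isolated)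
9 | (2R,3S)-3-(benzyloxy)-2-[4-(triisopropylsilyloxy)phenyl]-2,3-dihydro-4H-pyran-4-one (cis) | O1[C@H](c2ccc(O[Si](C(C)C)(C(C)C)C(C)C)cc2)[C@H](OCc2ccccc2)C(=O)C=C1 | intermediate (not isolated)
10 | (2R,3R)-3-(benzyloxy)-2-[4-(triisopropylsilyloxy)phenyl]-2,3-dihydro-4H-pyran-4-one (trans) | O1[C@H](c2ccc(O[Si](C(C)C)(C(C)C)C(C)C)cc2)[C@@H](OCc2ccccc2)C(=O)C=C1 | intermediate
11 | (2R,3R)-3-(benzyloxy)-5-(phenylsulfanyl)-2-[4-(triisopropylsilyloxy)phenyl]-2,3-dihydro-4H-pyran-4-one | O1[C@H](c2ccc(O[Si](C(C)C)(C(C)C)C(C)C)cc2)[C@@H](OCc2ccccc2)C(=O)C(Sc2ccccc2)=C1 | intermediate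
12 | (2R,3R)-3-(benzyloxy)-5-(phenylsulfinyl)-2-[4-(triisopropylsilyloxy)phenyl]-2,3-dihydro-4H-pyran-4-one (both sulfur epimers) | O1[C@H](c2ccc(O[Si](C(C)C)(C(C)C)C(C)C)cc2)[C@@H](OCc2ccccc2)C(=O)C(S(=O)c2ccccc2)=C1 | intermediate
13 | methyl acetoacetate | COC(=O)CC(C)=O | starting material
14 | methyl 3-(trimethylsilyloxy)but-2-enoate (E/Z mixture) | COC(=O)C=C(C)O[Si](C)(C)C | intermediate
15 | 1-methoxy-1,3-bis(trimethylsilyloxy)buta-1,3-diene | COC(O[Si](C)(C)C)=CC(=C)O[Si](C)(C)C | intermediate
16 | (2R,3R)-3-(benzyloxy)-5-methoxy-4a-(phenylsulfinyl)-2-[4-(triisopropylsilyloxy)phenyl]-5,7-bis(trimethylsilyloxy)-2,3,4a,5,8,8a-hexahydro-4H-chromen-4-one (cis-fused, mixture at the new centres) | O1[C@H](c2ccc(O[Si](C(C)C)(C(C)C)C(C)C)cc2)[C@@H](OCc2ccccc2)C(=O)C2(S(=O)c3ccccc3)C1CC(O[Si](C)(C)C)=CC2(OC)O[Si](C)(C)C | intermediate (not isolated)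
17 | (2R,3R)-3-(benzyloxy)-5-methoxy-2-[4-(triisopropylsilyloxy)phenyl]-5,7-bis(trimethylsilyloxy)-2,3,5,8-tetrahydro-4H-chromen-4-one (mixture at C5) | O1[C@H](c2ccc(O[Si](C(C)C)(C(C)C)C(C)C)cc2)[C@@H](OCc2ccccc2)C(=O)C2=C1CC(O[Si](C)(C)C)=CC2(OC)O[Si](C)(C)C | intermediate (not isolated)
18 | (2R,3R)-3-(benzyloxy)-5,7-dihydroxy-2-[4-(triisopropylsilyloxy)phenyl]-2,3-dihydro-4H-chromen-4-one | Oc1cc(O)c2c(c1)O[C@H](c1ccc(O[Si](C(C)C)(C(C)C)C(C)C)cc1)[C@@H](OCc1ccccc1)C2=O | intermediate
19 | (2R,3R)-3,5,7-trihydroxy-2-[4-(triisopropylsilyloxy)phenyl]-2,3-dihydro-4H-chromen-4-one | Oc1cc(O)c2c(c1)O[C@H](c1ccc(O[Si](C(C)C)(C(C)C)C(C)C)cc1)[C@@H](O)C2=O | intermediate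
20 | 2-methyl-2-vinyloxirane (racemic) | C=CC1(C)CO1 | starting material
21 | (2E)-4-chloro-2-methylbut-2-en-1-ol | C/C(=C\CCl)CO | intermediate
22 | (2R,3R)-3,5-dihydroxy-7-{[(2E)-4-hydroxy-3-methylbut-2-en-1-yl]oxy}-2-[4-(triisopropylsilyloxy)phenyl]-2,3-dihydro-4H-chromen-4-one | C/C(=C\COc1cc(O)c2c(c1)O[C@H](c1ccc(O[Si](C(C)C)(C(C)C)C(C)C)cc1)[C@@H](O)C2=O)CO | intermediate
23 | (2R,3R)-3,5-dihydroxy-7-{[(2E)-4-hydroxy-3-methylbut-2-en-1-yl]oxy}-2-(4-hydroxyphenyl)-2,3-dihydro-4H-chromen-4-one | C/C(=C\COc1cc(O)c2c(c1)O[C@H](c1ccc(O)cc1)[C@@H](O)C2=O)CO | target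

**Step count and risks**

Total steps: 15. Longest linear sequence: 11 steps (steps 1, 2, 3, 4, 6, 7, 8, 11, 12, 14, 15).

Steps most likely to fail:

1. Step 11 (the step carrying the label). The push–pull enol ether bond may react too slowly with the diene at a temperature the sulfoxide tolerates, the sulfinyl group may be diverted by silyl transfer into Pummerer-type chemistry, or the released sulfenic acid may consume the diene before cycloaddition is complete. The fallback makes the same two bonds stepwise by known polar chemistry, setting out from 12 and 13 and coming back at 18. The dianion of 13 (NaH, then n-BuLi, THF, 0 °C) should add at −78 °C through its terminal carbon to C8a of 12, as enolates add to 2-sulfinyl enones. A cold acetic acid quench should then give the Michael adduct methyl 4-[(5R,6R)-5-(benzyloxy)-4-oxo-3-(phenylsulfinyl)-6-[4-(triisopropylsilyloxy)phenyl]oxan-2-yl]-3-oxobutanoate F1. NaOMe in MeOH at 0 °C should close the C4a–C5 bond by Dieckmann condensation, and gentle warming should expel benzenesulfenic acid and let the triketone tautomerise to 18.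

2. Step 6. Face selectivity at the aldehyde may drop with the 4-oxygenated diene. Equilibration at C3 may be slow or incomplete. The C2–O1 bond, which is para-oxybenzylic and carries a good leaving group, may ionise in acid or open by retro-oxa-Michael reaction in base, either of which would erode the configuration at C2. The fallback separates the two stereocentres, setting out from 7 and coming back at 10. The unsubstituted diene trans-1-methoxy-3-(trimethylsilyloxy)buta-1,3-diene under the same (S)-BINOL/Ti(OiPr)4 and TFA protocol should give (2S)-2-[4-(triisopropylsilyloxy)phenyl]-2,3-dihydro-4H-pyran-4-one F2, with only C2 to control. Enolisation with LiN(SiMe3)2 (THF, −78 °C) and hydroxylation with 2-(phenylsulfonyl)-3-phenyloxaziridine, anti to the aryl group, should give (2R,3R)-3-hydroxy-2-[4-(triisopropylsilyloxy)phenyl]-2,3-dihydro-4H-pyran-4-one F3. Benzylation with benzyl 2,2,2-trichloroacetimidate and catalytic TfOH should then give 10.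

3. Step 7. The sulfenyl chloride may attack the electron-rich silyloxyarene in competition with C5, or the addition across C5=C6 may not be followed cleanly by loss of HCl. The fallback replaces electrophilic sulfenylation by halogenation and cross-coupling, setting out from 10 and coming back at 11. Iodination (I2, pyridine, CH2Cl2, rt) should give (2R,3R)-3-(benzyloxy)-5-iodo-2-[4-(triisopropylsilyloxy)phenyl]-2,3-dihydro-4H-pyran-4-one F4. Carbon–sulfur coupling with thiophenol (Pd2(dba)3, Xantphos, iPr2NEt, dioxane, 80 °C) should then give 11.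

Further compounds
F1 | step 11 | methyl 4-[(5R,6R)-5-(benzyloxy)-4-oxo-3-(phenylsulfinyl)-6-[4-(triisopropylsilyloxy)phenyl]oxan-2-yl]-3-oxobutanoate | O1[C@H](c2ccc(O[Si](C(C)C)(C(C)C)C(C)C)cc2)[C@@H](OCc2ccccc2)C(=O)C(S(=O)c2ccccc2)C1CC(=O)CC(=O)OC
F2 | step 6 | (2S)-2-[4-(triisopropylsilyloxy)phenyl]-2,3-dihydro-4H-pyran-4-one | O1[C@H](c2ccc(O[Si](C(C)C)(C(C)C)C(C)C)cc2)CC(=O)C=C1
F3 | step 6 | (2R,3R)-3-hydroxy-2-[4-(triisopropylsilyloxy)phenyl]-2,3-dihydro-4H-pyran-4-one | O1[C@H](c2ccc(O[Si](C(C)C)(C(C)C)C(C)C)cc2)[C@@H](O)C(=O)C=C1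
F4 | step 7 | (2R,3R)-3-(benzyloxy)-5-iodo-2-[4-(triisopropylsilyloxy)phenyl]-2,3-dihydro-4H-pyran-4-one | O1[C@H](c2ccc(O[Si](C(C)C)(C(C)C)C(C)C)cc2)[C@@H](OCc2ccccc2)C(=O)C(I)=C1
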